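Ring C is cut at O1–C8a and C4–C4a, and ring A is taken at the oxidation level of a p-quinone monoketal, which the para pair of oxygens on C5 and C8 permits. In 3,4,4-trimethoxycyclohexa-2,5-dienone the future C8a is the free β-carbon and the future C4a the α-carbon, so the alkoxide of ethyl (S)-3-(3,4-dimethoxyphenyl)-3-hydroxypropanoate should add through oxygen at C8a and the enolate so formed should acylate itself at C4a with the ester. Loss of methanol then aromatises ring A. One operation thus builds both bonds of the pyranone ring with fixed regiochemistry while C2, set beforehand by asymmetric hydrogenation, stays untouched; a final O-methylation at C5 completes the target.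

Key step: step 3

Remark on the chemistry: the target is the (2S)-flavanone. The transient stereocentres C4a and C8a of intermediates 6 and 7 are expected as mixtures, are left undefined in the SMILES and are erased on aromatisation.

Step 1
Reactants: 1 3,4-dimethoxyphenol
Product: 2 3,4,4-trimethoxycyclohexa-2,5-dien-1-one
Conditions: PhI(OAc)2 (1.1 equiv), MeOH, 0 °C → rt
Reagents that add atoms: methanol, CO
Why: Oxidative dearomatisation of a p-methoxyphenol by trivalent iodine, in which methanol should trap the activated phenol at the methoxy-bearing para carbon and give the p-quinone monoketal regiospecifically.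

Step 2
Reactants: 3 ethyl 3-(3,4-dimethoxyphenyl)-3-oxopropanoate
Product: 4 ethyl (S)-3-(3,4-dimethoxyphenyl)-3-hydroxypropanoate
Conditions: RuCl2[(R)-BINAP] (cat.), H2 (50 atm), EtOH, 50 °C
Reagents that add atoms: none
Why: Noyori asymmetric hydrogenation of a β-keto ester, in which the substrate chelates divalent ruthenium through both carbonyls and the (R)-BINAP ligand should direct hydride to the face that gives the (S)-carbinol, as with ethyl benzoylacetate.

Step 3
Reactants: 4 ethyl (S)-3-(3,4-dimethoxyphenyl)-3-hydroxypropanoate, 2 3,4,4-trimethoxycyclohexa-2,5-dien-1-one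
Product: 8 (S)-2-(3,4-dimethoxyphenyl)-5-hydroxy-7,8-dimethoxychroman-4-one, via sodium alkoxide of the hydroxy ester 5 (not isolated), via oxa-Michael adduct sodium enolate 6 (not isolated), via bicyclic diketone ketal 7 (not isolated)
Conditions: NaN(SiMe3)2 (1.05 equiv), THF, −78 °C; then 2 (1.2 equiv), −78 → 0 °C; then AcOH, PPTS (cat.), CH2Cl2, rt
Reagents that add atoms: none
Why: Proposed new method: alkoxide 5 should add in an oxa-Michael fashion to the unsubstituted β-carbon of dienone 2 (the future C8a), and the resulting enolate 6 should attack the ethyl ester through its α-carbon (the future C4a) in an intramolecular Claisen (Dieckmann-type) acylation that expels ethoxide and is driven by formation of the stabilised β-diketonate of 7; mild acid then ionises the allylic ketal at C8, and loss of methanol plus enolisation aromatises ring A to the 5-hydroxy-7,8-dimethoxy pattern. The closest known reaction types are the oxa-Michael/Dieckmann annulation of hydroxy esters such as methyl glycolate with acrylates and the Michael/Dieckmann (Hauser–Kraus-type) annulations of quinone monoketals with ester-bearing carbanions, which use the same β-then-α polarity of the dienone. Ring C closes in the Claisen step by 6-exo-trig attack of the enolate carbon on the ester carbonyl, after the intermolecular C–O bond formation. No stereocentre of the product is created: C2 comes from 4 with its C–O bond intact (retention), the transient centres at C4a and C8a vanish on aromatisation, and base-induced opening of ring C is not expected because O1 is an alkoxide-type leaving group until ring A is aromatic and the C4 carbonyl is masked as a diketonate. The step needs O-addition at the future C8a and not at the methoxy-bearing β-carbon (the future C7), which the 3-methoxy group secures by turning that carbon into a deactivated, hindered vinylogous ester position, and it needs O- over C-reactivity of 4, secured by using one equivalent of base so that only the hydroxyl is deprotonated.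

Step 4
Reactants: 8 (S)-2-(3,4-dimethoxyphenyl)-5-hydroxy-7,8-dimethoxychroman-4-one
Product: 9 (S)-2-(3,4-dimethoxyphenyl)-5,7,8-trimethoxychroman-4-one
Conditions: MeI (excess), Ag2O, MeCN, rt → 40 °C, dark
Reagents that add atoms: iodomethane, CI
Why: Silver-assisted O-methylation (Purdie-type Williamson etherification), in which Ag2O activates iodomethane and acts as an insoluble mild base, so the hydrogen-bonded 5-hydroxyl should be methylated without the soluble strong base that would open ring C by E1cB elimination and racemise C2.

Compound list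
1 | 3,4-dimethoxyphenol | COc1ccc(O)cc1OC | starting material
2 | 3,4,4-trimethoxycyclohexa-2,5-dien-1-one | COC1=CC(=O)C=CC1(OC)OC | intermediate
3 | ethyl 3-(3,4-dimethoxyphenyl)-3-oxopropanoate | CCOC(=O)CC(=O)c1ccc(OC)c(OC)c1 | starting material
4 | ethyl (S)-3-(3,4-dimethoxyphenyl)-3-hydroxypropanoate | CCOC(=O)C[C@H](O)c1ccc(OC)c(OC)c1 | intermediate
5 | sodium (1S)-1-(3,4-dimethoxyphenyl)-3-ethoxy-3-oxopropan-1-olate (sodium alkoxide of 4, not isolated) | CCOC(=O)C[C@H]([O-])c1ccc(OC)c(OC)c1.[Na+] | intermediate
6 | sodium enolate of ethyl (3S)-3-(3,4-dimethoxyphenyl)-3-[(5,6,6-trimethoxy-3-oxocyclohex-4-en-1-yl)oxy]propanoate (oxa-Michael adduct, not isolated) | CCOC(=O)C[C@H](OC1C=C([O-])C=C(OC)C1(OC)OC)c1ccc(OC)c(OC)c1.[Na+] | intermediate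
7 | (2S)-2-(3,4-dimethoxyphenyl)-7,8,8-trimethoxy-2,3,8,8a-tetrahydro-4H-chromene-4,5(4aH)-dione (formed as its sodium enolate, protonated by AcOH, not isolated) | COc1ccc([C@@H]2CC(=O)C3C(=O)C=C(OC)C(OC)(OC)C3O2)cc1OC | intermediate
8 | (S)-2-(3,4-dimethoxyphenyl)-5-hydroxy-7,8-dimethoxychroman-4-one | COc1ccc([C@@H]2CC(=O)c3c(O)cc(OC)c(OC)c3O2)cc1OC | intermediate
9 | (S)-2-(3,4-dimethoxyphenyl)-5,7,8-trimethoxychroman-4-one | COc1ccc([C@@H]2CC(=O)c3c(OC)cc(OC)c(OC)c3O2)cc1OC | target

Total step count: 4. Longest linear sequence: 3 steps (step 1 or step 2, then steps 3 and 4).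

Steps most likely to fail

Step 3 (proposed new method). Reversal of the oxa-Michael addition, together with retro-aldol cleavage or E1cB dehydration of alkoxide 5, may outrun the intramolecular Claisen acylation, or the conjugate addition may stray to the methoxy-bearing carbon. The fallback uses known chemistry, sets out from 1 and 4 and comes back at 7; it forms the two bonds in the opposite order. Phenol 1 is brominated para to its 3-methoxy group (NBS, MeCN, 0 °C) to 2-bromo-4,5-dimethoxyphenol F1. Ester 4 is converted (MeNH(OMe)·HCl, i-PrMgCl, THF, −20 °C) into the Weinreb amide (S)-3-(3,4-dimethoxyphenyl)-3-hydroxy-N-methoxy-N-methylpropanamide F2. The dianion of F1 (n-BuLi, 2 equiv, THF, −78 °C), acylated by the chloromagnesium alkoxide of F2, should give (S)-3-(3,4-dimethoxyphenyl)-3-hydroxy-1-(2-hydroxy-4,5-dimethoxyphenyl)propan-1-one F3, which carries the C4–C4a bond. PhI(OAc)2 in MeOH should then oxidise its p-methoxyphenol to the acyl quinone monoketal 2-[(S)-3-(3,4-dimethoxyphenyl)-3-hydroxypropanoyl]-4,4,5-trimethoxycyclohexa-2,5-dien-1-one F4. In F4 the side-chain hydroxyl should add 6-endo to the doubly activated β-carbon (O1–C8a bond) to give diketone ketal 7, which PPTS aromatises to 8 as in step 3.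

Step 4. The hydrogen-bonded 5-hydroxyl may alkylate sluggishly, and any forcing with base may open ring C by E1cB elimination and erode the configuration at C2. The fallback sets out from 8 and comes back at 9; it removes the C4 carbonyl for the duration of the methylation. NaBH4 (MeOH, 0 °C) should reduce 8 to the 2,4-cis diol (2S,4S)-2-(3,4-dimethoxyphenyl)-7,8-dimethoxychromane-4,5-diol F5. Its phenol, no longer chelated and no longer part of a system that can open by enolisation, is methylated (MeI, K2CO3, acetone, rt) to (2S,4S)-2-(3,4-dimethoxyphenyl)-5,7,8-trimethoxychroman-4-ol F6. Oxidation of the benzylic alcohol (MnO2, CH2Cl2, rt, or Dess–Martin periodinane) returns the ketone as 9.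

Step 2. Enantioface discrimination may be incomplete with the electron-rich aryl ketone, and a lowered enantiomeric purity would be carried through to 9. The fallback sets out from 3 and comes back at 4; it replaces asymmetric catalysis by resolution. NaBH4 (EtOH, 0 °C) reduces 3 to racemic ethyl 3-(3,4-dimethoxyphenyl)-3-hydroxypropanoate F7. A lipase (Burkholderia cepacia lipase, vinyl acetate, t-BuOMe, rt) should acetylate the (R)-alcohol selectively, in line with the usual preference of lipases for secondary benzylic alcohols, to ethyl (R)-3-acetoxy-3-(3,4-dimethoxyphenyl)propanoate F8. The unreacted (S)-alcohol 4 is separated by chromatography.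

Further compounds
F1 | step 3 | 2-bromo-4,5-dimethoxyphenol | COc1cc(O)c(Br)cc1OC
F2 | step 3 | (S)-3-(3,4-dimethoxyphenyl)-3-hydroxy-N-methoxy-N-methylpropanamide | CON(C)C(=O)C[C@H](O)c1ccc(OC)c(OC)c1
F3 | step 3 | (S)-3-(3,4-dimethoxyphenyl)-3-hydroxy-1-(2-hydroxy-4,5-dimethoxyphenyl)propan-1-one | COc1cc(O)c(C(=O)C[C@H](O)c2ccc(OC)c(OC)c2)cc1OC
F4 | step 3 | 2-[(S)-3-(3,4-dimethoxyphenyl)-3-hydroxypropanoyl]-4,4,5-trimethoxycyclohexa-2,5-dien-1-one | COC1=CC(=O)C(C(=O)C[C@H](O)c2ccc(OC)c(OC)c2)=CC1(OC)OC
F5 | step 4 | (2S,4S)-2-(3,4-dimethoxyphenyl)-7,8-dimethoxychromane-4,5-diol | COc1ccc([C@@H]2C[C@H](O)c3c(O)cc(OC)c(OC)c3O2)cc1OC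
F6 | step 4 | (2S,4S)-2-(3,4-dimethoxyphenyl)-5,7,8-trimethoxychroman-4-ol | COc1ccc([C@@H]2C[C@H](O)c3c(OC)cc(OC)c(OC)c3O2)cc1OC
F7 | step 2 | racemic ethyl 3-(3,4-dimethoxyphenyl)-3-hydroxypropanoate | CCOC(=O)CC(O)c1ccc(OC)c(OC)c1
F8 | step 2 | ethyl (R)-3-acetoxy-3-(3,4-dimethoxyphenyl)propanoate | CCOC(=O)C[C@@H](OC(C)=O)c1ccc(OC)c(OC)c1
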